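Rings: A = cyclohexane carrying the acetate, B = cyclohexene, C = seven-membered ketone ring, D = lactone, E = furan. The plan rests on ring C: its furyl ketone C=O is joined through one CH2 to the quaternary C(CH3) of ring A, which lies β to the oxygen-bearing ring A carbon (through CH(CH3)) and has its methyl axial and cis to the angular CH2O of ring D; with the ring A carbon as a ketone this is a 1,5-diketone.
Last disconnections: the acetate comes from the ring A ketone (equatorial hydride delivery, SN2 inversion with acetate, desilylation); ring C is opened at the CH2–C(quaternary) bond to a 3-acetylfuran-2-yl group on ring B and a 2,3-dimethylcyclohexenone (ring A).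
Ring A: aldol condensation of a 1,5-diketone (2-oxobutyl arm on the angular carbon, acetyl on the neighbouring CH), both ketones released together from 1,1-disubstituted alkenes; ring D: MnO2 lactonisation of an ene-1,4-diol.
The three CH stereocentres of ring B are relayed from the angular carbon on a cyclohexadienone: Stille coupling brings in ring E, an isopropenyl copper reagent adds anti to the angular arm, then protonation and axial hydride delivery set the rest.
Ring B is made first: catalytic asymmetric Michael addition of an alkylated oxalacetate to methyl vinyl ketone fixes the angular carbon and aldol condensation closes the ring. Order of ring formation: B, D, A, C.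

Key step: step 18

Assumption: the route is written for the pseudoenantiomer of the step 4 catalyst that delivers the R configuration at the quaternary carbon.

Locants for the ring B intermediates: C1 = carbinol or carbonyl carbon (later C–OTBS); C2=C3 = alkene, C3 carrying the CH2O group (later the lactone carbonyl); C4 = angular quaternary carbon; C5 = carbon that receives isopropenyl (later acetyl); C6 = carbon that receives the furyl group.

Step 1
Reactants: 1 3-acetylfuran
Product: 2 2-(furan-3-yl)-2-methyl-1,3-dioxolane
Conditions: HOCH2CH2OH, PPTS (cat.), benzene, reflux, Dean–Stark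
Reagents that add atoms: ethylene glycol, OCCO
Why: Acid-catalysed ketalisation with azeotropic removal of water masks the acetyl group as a dioxolane, which later directs lithiation and withstands the organometallic and hydride steps; no stereocentre is formed.

Step 2
Reactants: 2 2-(furan-3-yl)-2-methyl-1,3-dioxolane
Product: 3 tributyl[3-(2-methyl-1,3-dioxolan-2-yl)furan-2-yl]stannane
Conditions: n-BuLi, THF, −78 → −20 °C; Bu3SnCl, −78 °C → rt
Reagents that add atoms: tributyltin chloride, CCCC[Sn](Cl)(CCCC)CCCC
Why: Directed ortho-lithiation: n-BuLi removes the proton at C2 of the furan, which is flanked by the ring oxygen and the coordinating dioxolane, and Bu3SnCl traps the 2-furyllithium as the stannane.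

Step 3
Reactants: 4 diethyl oxalacetate sodium salt; 5 2-(bromomethyl)but-1-ene
Product: 6 diethyl 2-(2-methylidenebutyl)-3-oxobutanedioate
Conditions: NaI (cat.), DMF, rt → 40 °C
Reagents that add atoms: none
Why: SN2 C-alkylation of the stabilised sodium enolate of a β-keto ester (oxalacetic ester alkylation) by a primary allylic bromide; the new CH remains enolisable, so its configuration is of no consequence.

Step 4
Reactants: 6 diethyl 2-(2-methylidenebutyl)-3-oxobutanedioate; 7 methyl vinyl ketone
Product: 8 diethyl (2R)-2-(2-methylidenebutyl)-3-oxo-2-(3-oxobutyl)butanedioate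
Conditions: 9-O-(9-phenanthryl)cupreine or 9-O-(9-phenanthryl)cupreidine (10 mol %, pseudoenantiomer chosen for the (2R) product), CH2Cl2, −20 °C
Reagents that add atoms: none
Why: Organocatalytic asymmetric Michael addition of an α-substituted β-keto ester to a vinyl ketone: the bifunctional cinchona base holds the hydrogen-bonded enolate as an ion pair, activates the enone through its phenolic OH and exposes one enolate face, which sets the quaternary (later angular) carbon as R.

Step 5
Reactants: 8 diethyl (2R)-2-(2-methylidenebutyl)-3-oxo-2-(3-oxobutyl)butanedioate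
Product: 10 diethyl (1R)-1-(2-methylidenebutyl)-4-oxocyclohex-2-ene-1,2-dicarboxylate, via ketol 9 (not isolated)
Conditions: pyrrolidine (0.3 equiv), AcOH (0.3 equiv), toluene, 60 °C
Reagents that add atoms: none
Why: Intramolecular aldol condensation, the ring-closing half of a Robinson annulation: the enamine of the methyl ketone attacks the strongly electrophilic α-keto ester carbonyl in the only ring size open to it (six) and loss of water gives the cyclohexenone of ring B, the quaternary carbon being untouched.

Step 6
Reactants: 10 diethyl (1R)-1-(2-methylidenebutyl)-4-oxocyclohex-2-ene-1,2-dicarboxylate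
Product: 11 (4R)-3,4-bis(hydroxymethyl)-4-(2-methylidenebutyl)cyclohex-2-en-1-ol (C1 epimers)
Conditions: (Me2CHCH2)2AlH (8 equiv), CH2Cl2, −78 → 0 °C; aq KNaC4H4O6
Reagents that add atoms: none
Why: Hydride reduction with (Me2CHCH2)2AlH takes the enone carbonyl (1,2-addition) and both esters to the alcohol level, which frees the two CH2OH groups for the tether of step 7; the carbinol epimers converge in step 8.

Step 7
Reactants: 11 (4R)-3,4-bis(hydroxymethyl)-4-(2-methylidenebutyl)cyclohex-2-en-1-ol
Product: 12 acetonide alcohol (11 with its two CH2OH groups bridged as O–CMe2–O in a seven-membered dioxepine ring)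
Conditions: Me2C(OMe)2, PPTS (cat.), CH2Cl2, rt
Reagents that add atoms: 2,2-dimethoxypropane, COC(C)(C)OC
Why: Acetal exchange can bridge only the two primary hydroxyls, which sit on neighbouring ring atoms, and the seven-membered isopropylidene acetal ties the angular CH2O back toward C3, which is what step 11 relies on.

Step 8
Reactants: 12 acetonide alcohol
Product: 14 dienone acetonide (cyclohexa-2,5-dien-1-one of the same skeleton), via enone acetonide 13 (not isolated)
Conditions: IBX (4 equiv), DMSO, rt then 75 °C
Reagents that add atoms: none
Why: IBX first oxidises the allylic alcohol to the enone and then, in excess and with heating, dehydrogenates the only enolisable CH2–CH2 side (IBX dehydrogenation of ketones) to the cross-conjugated dienone; no stereocentre is affected.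

Step 9
Reactants: 14 dienone acetonide
Product: 15 6-iodo dienone acetonide
Conditions: I2, pyridine, CH2Cl2, 0 °C → rt
Reagents that add atoms: iodine, [I][I]
Why: α-Iodination of an enone with I2–pyridine (conjugate addition of pyridine, iodination of the enolate, elimination) takes place on the CH=CH arm, since the other arm is β,β-disubstituted and does not accept pyridine.

Step 10
Reactants: 15 6-iodo dienone acetonide; 3 tributyl[3-(2-methyl-1,3-dioxolan-2-yl)furan-2-yl]stannane
Product: 16 6-furyl dienone acetonide (C6 carries 3-(2-methyl-1,3-dioxolan-2-yl)furan-2-yl)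
Conditions: Pd2(dba)3 (3 mol %), AsPh3 (12 mol %), CuI (10 mol %), NMP, rt → 50 °C
Reagents that add atoms: none
Why: Stille coupling of the α-iodoenone with the 2-furylstannane under zerovalent palladium with AsPh3 and CuI, conditions suited to hindered α-iodoenones, attaches ring E with the acetyl group still masked.

Step 11
Reactants: 16 6-furyl dienone acetonide; 17 isopropenylmagnesium bromide
Product: 18 cyclohex-2-enone acetonide with C5 isopropenyl cis to the C4 CH2O group and trans to the C6 furyl group
Conditions: CuBr·SMe2 (0.3 equiv), THF, −78 → −40 °C; aq NH4Cl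
Reagents that add atoms: none
Why: Copper-catalysed conjugate addition of the Grignard reagent reaches only the β-CH of the furyl-substituted arm (the other arm is β,β-disubstituted) and comes from the face opposite the freely rotating 2-methylidenebutyl arm on C4, that is the face of the tied-back CH2O, as additions to C1 of steroidal 1,4-dien-3-ones come anti to the angular methyl; the epimerisable C6 next to the ketone settles with the furyl group equatorial and trans to isopropenyl.

Step 12
Reactants: 18 cyclohex-2-enone acetonide
Product: 19 allylic alcohol with the C1 OH trans to the C6 furyl group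
Conditions: NaBH4, CeCl3·7H2O, MeOH, −78 °C
Reagents that add atoms: none
Why: Luche reduction: CeCl3 directs 1,2-hydride delivery to the enone, and attack along the unhindered axial trajectory gives the equatorial allylic alcohol, trans to the furyl group.

Step 13
Reactants: 19 allylic alcohol
Product: 20 TBS ether of 19
Conditions: TBSCl, imidazole, DMAP (cat.), DMF, 40 °C
Reagents that add atoms: tert-butyldimethylsilyl chloride, CC(C)(C)[Si](C)(C)Cl
Why: Silylation of the secondary alcohol as the TBS ether under imidazole conditions, which leave both ketals intact.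

Step 14
Reactants: 20 TBS ether
Product: 21 diol with C1 OTBS, C5 isopropenyl and C6 3-acetylfuran-2-yl (both ketals removed)
Conditions: PPTS, MeOH–H2O (10:1), 40 °C
Reagents that add atoms: water, O
Why: Mild acid hydrolysis cleaves the strained seven-membered acetonide and the dioxolane of the aryl ketone together (acetal hydrolysis), whereas a secondary TBS ether withstands PPTS.

Step 15
Reactants: 21 diol
Product: 24 lactone of rings B and D (C3 carbonyl joined through O to the C4 CH2), via hydroxy enal 22 (not isolated), via lactol 23 (not isolated)
Conditions: MnO2 (excess), CH2Cl2, rt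
Reagents that add atoms: none
Why: MnO2 oxidises only the allylic primary alcohol; the enal is captured by the neighbouring neopentyl CH2OH as a lactol, whose allylic C–H is oxidised in turn, so that the lactone carbonyl of ring D ends on the alkene carbon (oxidative lactonisation of an ene-1,4-diol).

Step 16
Reactants: 24 lactone
Product: 26 triketone (lactone carrying 3-acetylfuran-2-yl on C6 with acetyl on C5 and a 2-oxobutyl arm on C4), via tetrol 25 (not isolated)
Conditions: OsO4 (2 mol %), NaIO4 (5 equiv), 2,6-lutidine, dioxane–H2O (3:1), rt
Reagents that add atoms: OsO4, O=[Os](=O)(=O)=O; NaIO4, [Na+].[O-]I(=O)(=O)=O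
Why: Lemieux–Johnson cleavage (OsO4-catalysed dihydroxylation followed by periodate glycol cleavage) turns both electron-rich 1,1-disubstituted alkenes into ketones, while the conjugated lactone alkene and the acyl-deactivated furan react much more slowly.

Step 17
Reactants: 26 triketone
Product: 28 ring A enone carrying the 3-acetylfuran-2-yl group on ring B (precursor of the key step), via ketol 27 (not isolated)
Conditions: KOt-Bu (0.3 equiv), t-BuOH–THF, 0 °C → rt
Reagents that add atoms: none
Why: Intramolecular aldol condensation under reversible alkoxide conditions: the six-membered closures are fastest, and the one that ends in the more substituted enone (ethyl ketone CH2 onto the acetyl carbonyl) is drained by dehydration, as in the cyclisation of 2,5- and 2,6-diketones to 2-alkyl-3-methyl enones; the ring fusion CH, α to the acetyl group, keeps its equatorial substituents and gives the trans-fused ring A.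

Step 18
Reactants: 28 ring A enone with 3-acetylfuran-2-yl on ring B
Product: 29 pentacyclic ring A ketone (rings A to E; quaternary C–CH3 axial and cis to the angular CH2O, secondary methyl equatorial)
Conditions: LiN(SiMe3)2 (1.1 equiv), THF, −78 → 0 °C; AcOH
Reagents that add atoms: none
Why: Proposed new method: LiN(SiMe3)2 removes a proton from the acetyl CH3 on the furan, the most acidic and most accessible C–H, and the carbon of this lithium enolate adds to the β-carbon of the ring A enone in a 7-exo-trig conjugate addition that closes ring C and creates the quaternary carbon; the closest known reaction type is the intramolecular Michael addition of ketone enolates to β,β-disubstituted cyclohexenones, known for five- and six-membered rings. The furyl group is equatorial on ring B, next to the ring fusion CH, so the three-atom tether can reach the β-carbon only in the equatorial direction, which is also the side away from the axial CH2O of ring D; the new C–CH2 bond therefore ends equatorial and the methyl axial, cis to CH2O. The ring A enolate formed is more basic than the new ring C ketone, so proton transfer through HN(SiMe3)2 shifts the charge to the CH2 beside the furyl ketone, which pulls the equilibrium away from retro-Michael cleavage, and the CH(CH3) carbon, protonated α to the ring A ketone, equilibrates to the equatorial methyl. The step needs site selectivity in deprotonation and in addition: the ring A α′-CH2 is less acidic and its enolate is unproductive and reversible, 1,2-addition would need a nine-membered ring, and the unsaturated lactone of ring B cannot be reached from the equatorial furyl group because that would require a 1,3-diaxial bridge across the rigid trans-fused ring B.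

Step 19
Reactants: 29 pentacyclic ring A ketone
Product: 30 axial ring A alcohol
Conditions: NaBH4, MeOH–CH2Cl2 (1:1), −40 °C
Reagents that add atoms: none
Why: Borohydride reduction of the more electrophilic dialkyl ketone (the ring C carbonyl is deactivated by conjugation with the furan and the lactone is inert at low temperature); axial attack is blocked by the axial CH3 and CH2O groups on both β-carbons, so hydride enters equatorially and the new carbinol carbon has its OH axial.

Step 20
Reactants: 30 axial ring A alcohol
Product: 31 equatorial acetate (TBS ether of the target)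
Conditions: PPh3, diisopropyl azodicarboxylate, AcOH, toluene, 0 °C → rt
Reagents that add atoms: acetic acid, CC(=O)O
Why: Mitsunobu reaction: the axial alcohol is activated as its oxyphosphonium ion and displaced by acetate in an SN2 process with inversion, which gives the equatorial acetate, trans to the neighbouring equatorial methyl.

Step 21
Reactants: 31 equatorial acetate, TBS ether
Product: 32 CNP0182929.2
Conditions: HF·pyridine, pyridine, THF, 0 °C → rt
Reagents that add atoms: none
Why: Fluoride cleavage of the silyl ether under buffered, non-basic conditions, which spare the acetate, the unsaturated lactone and the furan.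

Compound list
1 | 3-acetylfuran | CC(=O)c1ccoc1 | starting material
2 | 2-(furan-3-yl)-2-methyl-1,3-dioxolane | CC1(OCCO1)c1ccoc1 | intermediate
3 | tributyl[3-(2-methyl-1,3-dioxolan-2-yl)furan-2-yl]stannane | CCCC[Sn](CCCC)(CCCC)c1occc1C1(C)OCCO1 | intermediate
4 | diethyl oxalacetate sodium salt (sodium enolate of diethyl 2-oxobutanedioate) | [Na+].CCOC(=O)C=C([O-])C(=O)OCC | starting material
5 | 2-(bromomethyl)but-1-ene | C=C(CC)CBr | starting material
6 | diethyl 2-(2-methylidenebutyl)-3-oxobutanedioate (racemic, enolisable) | CCOC(=O)C(=O)C(CC(=C)CC)C(=O)OCC | intermediate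
7 | methyl vinyl ketone (but-3-en-2-one) | C=CC(C)=O | starting material
8 | diethyl (2R)-2-(2-methylidenebutyl)-3-oxo-2-(3-oxobutyl)butanedioate | C=C(CC)C[C@@](C(=O)C(=O)OCC)(CCC(C)=O)C(=O)OCC | intermediate
9 | ketol: diethyl (1R)-2-hydroxy-1-(2-methylidenebutyl)-4-oxocyclohexane-1,2-dicarboxylate (C2 epimers) | C=C(CC)C[C@@]1(C(=O)OCC)C(O)(C(=O)OCC)CC(=O)CC1 | intermediate
10 | diethyl (1R)-1-(2-methylidenebutyl)-4-oxocyclohex-2-ene-1,2-dicarboxylate | C=C(CC)C[C@@]1(C(=O)OCC)C(C(=O)OCC)=CC(=O)CC1 | intermediate
11 | (4R)-3,4-bis(hydroxymethyl)-4-(2-methylidenebutyl)cyclohex-2-en-1-ol (C1 epimers) | C=C(CC)C[C@@]1(CO)C(CO)=CC(O)CC1 | intermediate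
12 | acetonide alcohol: 11 with the C3 and C4 CH2OH groups bridged as O–CMe2–O (C1 epimers) | C=C(CC)C[C@@]12COC(C)(C)OCC1=CC(O)CC2 | intermediate
13 | enone acetonide: C1 ketone of 12 | C=C(CC)C[C@@]12COC(C)(C)OCC1=CC(=O)CC2 | intermediate
14 | dienone acetonide: 4-(2-methylidenebutyl)cyclohexa-2,5-dien-1-one with the C3 and C4 CH2O groups bridged as O–CMe2–O | C=C(CC)C[C@@]12COC(C)(C)OCC1=CC(=O)C=C2 | intermediate
15 | 6-iodo dienone acetonide | C=C(CC)C[C@@]12COC(C)(C)OCC1=CC(=O)C(I)=C2 | intermediate
16 | 6-furyl dienone acetonide: C6 carries 3-(2-methyl-1,3-dioxolan-2-yl)furan-2-yl | C=C(CC)C[C@@]12COC(C)(C)OCC1=CC(=O)C(c3occc3C4(C)OCCO4)=C2 | intermediate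
17 | isopropenylmagnesium bromide (prop-1-en-2-ylmagnesium bromide) | C=C(C)[Mg]Br | starting material
18 | cyclohex-2-enone acetonide: C5 isopropenyl cis to the C4 CH2O group and trans to the C6 ketal-protected furyl group | C=C(CC)C[C@@]12COC(C)(C)OCC1=CC(=O)[C@@H](c3occc3C4(C)OCCO4)[C@@H]2C(C)=C | intermediate
19 | allylic alcohol: C1 OH trans to the C6 furyl group, otherwise as 18 | C=C(CC)C[C@@]12COC(C)(C)OCC1=C[C@H](O)[C@@H](c3occc3C4(C)OCCO4)[C@@H]2C(C)=C | intermediate
20 | TBS ether of 19 | C=C(CC)C[C@@]12COC(C)(C)OCC1=C[C@H](O[Si](C)(C)C(C)(C)C)[C@@H](c3occc3C4(C)OCCO4)[C@@H]2C(C)=C | intermediate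
21 | diol: 3,4-bis(hydroxymethyl)cyclohex-2-ene with C1 OTBS, C4 2-methylidenebutyl, C5 isopropenyl, C6 3-acetylfuran-2-yl | C=C(CC)C[C@@]1(CO)C(CO)=C[C@H](O[Si](C)(C)C(C)(C)C)[C@@H](c2occc2C(C)=O)[C@@H]1C(C)=C | intermediate
22 | hydroxy enal: 21 with the C3 CH2OH oxidised to CHO | C=C(CC)C[C@@]1(CO)C(C=O)=C[C@H](O[Si](C)(C)C(C)(C)C)[C@@H](c2occc2C(C)=O)[C@@H]1C(C)=C | intermediate
23 | lactol: cyclic hemiacetal of 22 (anomers) | C=C(CC)C[C@@]12COC(O)C1=C[C@H](O[Si](C)(C)C(C)(C)C)[C@@H](c3occc3C(C)=O)[C@@H]2C(C)=C | intermediate
24 | lactone of rings B and D with C1 OTBS, C4 2-methylidenebutyl, C5 isopropenyl, C6 3-acetylfuran-2-yl | C=C(CC)C[C@@]12COC(=O)C1=C[C@H](O[Si](C)(C)C(C)(C)C)[C@@H](c3occc3C(C)=O)[C@@H]2C(C)=C | intermediate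
25 | tetrol: both 1,1-disubstituted alkenes of 24 dihydroxylated (diol epimers) | CCC(O)(CO)C[C@@]12COC(=O)C1=C[C@H](O[Si](C)(C)C(C)(C)C)[C@@H](c3occc3C(C)=O)[C@@H]2C(C)(O)CO | intermediate
26 | triketone: lactone with C4 2-oxobutyl, C5 acetyl, C6 3-acetylfuran-2-yl, C1 OTBS | CCC(=O)C[C@@]12COC(=O)C1=C[C@H](O[Si](C)(C)C(C)(C)C)[C@@H](c3occc3C(C)=O)[C@@H]2C(C)=O | intermediate
27 | ketol: ring A closed, tertiary alcohol at the former acetyl carbon (epimers) | O=C1C[C@@]23COC(=O)C2=C[C@H](O[Si](C)(C)C(C)(C)C)[C@@H](c4occc4C(C)=O)[C@@H]3C(C)(O)C1C | intermediate
28 | ring A enone (rings A, B, D) with 3-acetylfuran-2-yl and OTBS on ring B; precursor of the key step | O=C1C[C@@]23COC(=O)C2=C[C@H](O[Si](C)(C)C(C)(C)C)[C@@H](c4occc4C(C)=O)[C@@H]3C(C)=C1C | intermediate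
29 | pentacyclic ring A ketone (rings A to E), OTBS on ring B | O=C1C[C@@]23COC(=O)C2=C[C@H](O[Si](C)(C)C(C)(C)C)[C@H]2c4occc4C(=O)C[C@@](C)([C@@H]1C)[C@@H]23 | intermediate
30 | axial ring A alcohol, OTBS on ring B | O[C@@H]1C[C@@]23COC(=O)C2=C[C@H](O[Si](C)(C)C(C)(C)C)[C@H]2c4occc4C(=O)C[C@@](C)([C@@H]1C)[C@@H]23 | intermediate
31 | equatorial ring A acetate, OTBS on ring B | CC(=O)O[C@H]1C[C@@]23COC(=O)C2=C[C@H](O[Si](C)(C)C(C)(C)C)[C@H]2c4occc4C(=O)C[C@@](C)([C@@H]1C)[C@@H]23 | intermediate
32 | CNP0182929.2 | CC(=O)O[C@H]1C[C@@]23COC(=O)C2=C[C@H](O)[C@H]2c4occc4C(=O)C[C@@](C)([C@@H]1C)[C@@H]23 | target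

Total step count: 21. Longest linear sequence: 19 steps (steps 3 to 21, starting from 4); steps 1 and 2 make the stannane 3, which joins at step 10.

Steps most likely to fail

Step 18 (the labelled step). The addition may stall or run backwards by retro-Michael cleavage, because the acceptor carbon is fully substituted and the product carries a 1,3-diaxial CH3/CH2O pair; the face of attack may also be less well controlled than expected. The fallback uses known chemistry and runs from 28 to 29: kinetic enolisation and O-silylation of the acetylfuran (LiN(SiMe3)2, Me3SiCl, THF, −78 °C) should give the trimethylsilyl enol ether F1, and TiCl4 in CH2Cl2 at −78 °C then activates the ring A enone for an intramolecular Mukaiyama–Michael addition, a reaction type established for quaternary carbons at β,β-disubstituted enones; aqueous work-up returns the route at 29.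

Step 20. E2 elimination of the activated axial alcohol, which has axial hydrogens anti to it on both neighbours, may outrun displacement at this hindered carbon. The fallback runs from 30 to 31: ClCH2SO2Cl and pyridine should give the chloromethanesulfonate F2, which is displaced with inversion by CsOAc and 18-crown-6 in toluene (SN2 inversion of hindered secondary sulfonates by caesium carboxylates).

Step 4. Facial discrimination of this acyclic enolate, flanked by two carbonyl groups of similar size, may be insufficient, and every later stereocentre is relayed from this carbon. The fallback runs from 4 to 8 and makes the two bonds at the quaternary carbon in the reverse order: Michael addition of 4 to 7 (AcOH, EtOH, 0 °C) should give the keto diester F3, and asymmetric phase-transfer alkylation of F3 with 5 (chiral binaphthyl-based spiro ammonium bromide, K2CO3, toluene, 0 °C) then sets the quaternary carbon of 8.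

Further compounds
F1 | step 18 | trimethylsilyl enol ether of 28 (acetyl group as CH2=C(OSiMe3)) | O=C1C[C@@]23COC(=O)C2=C[C@H](O[Si](C)(C)C(C)(C)C)[C@@H](c4occc4C(=C)O[Si](C)(C)C)[C@@H]3C(C)=C1C
F2 | step 20 | chloromethanesulfonate of axial alcohol 30 | O=S(=O)(CCl)O[C@@H]1C[C@@]23COC(=O)C2=C[C@H](O[Si](C)(C)C(C)(C)C)[C@H]2c4occc4C(=O)C[C@@](C)([C@@H]1C)[C@@H]23
F3 | step 4 | diethyl 2-oxo-3-(3-oxobutyl)butanedioate | CCOC(=O)C(=O)C(CCC(C)=O)C(=O)OCC
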